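**Retrosynthetic overview**
1. Feature: in the pyrrole ring, C2 and C3 both carry bromine and C2 is bonded to N1. C2=C3 is therefore read as a 1-bromoalkyne (C2–Br already present) that takes up one Br+ at C3 while N1 closes onto C2. The bromine at C6 of the benzene ring is bought with the aniline.
2. N1–H ⇒ N1–SO2Tol: the sulfonyl group makes N–H acidic enough for the closure, damps the benzene ring towards Br+, and is removed last without reductants.
3. N1–C2 and C3–Br ⇒ ortho-(bromoethynyl)sulfonanilide + NBS (bromocyclisation, the only ring-forming event).
4. C≡C–Br ⇒ C≡C–SiMe3 (Si/Br exchange). C3a–C3 ⇒ iodide-selective Sonogashira coupling of tosylated 5-bromo-2-iodoaniline with trimethylsilylacetylene.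
5. Ring order: the benzene ring is purchased and the pyrrole ring is closed in step 4.

Key step: step 4

Remark: the target is planar and has no stereocentre or stereoaxis, so it is achiral. The question of a single enantiomer does not arise, and no step has to control configuration.

**Step 1**
Reactants: 1 5-bromo-2-iodoaniline; 2 4-toluenesulfonyl chloride
Product: 3 N-(5-bromo-2-iodophenyl)-4-methylbenzenesulfonamide
Conditions: TsCl (1.1 equiv), pyridine, 0 °C → rt
Reagents that add atoms: 4-toluenesulfonyl chloride, Cc1ccc(cc1)S(=O)(=O)Cl
Why: N-sulfonylation of an aniline (Hinsberg type) with pyridine as nucleophilic catalyst and HCl scavenger; the ortho-iodine and the low nucleophilicity of the monosulfonamide should hold the reaction at the mono-tosyl stage, and C–I and C–Br are not touched.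

**Step 2**
Reactants: 3 N-(5-bromo-2-iodophenyl)-4-methylbenzenesulfonamide; 4 trimethylsilylacetylene
Product: 5 N-{5-bromo-2-[(trimethylsilyl)ethynyl]phenyl}-4-methylbenzenesulfonamide
Conditions: PdCl2(PPh3)2 (2 mol %), CuI (4 mol %), Et3N (3 equiv), THF (degassed), rt
Reagents that add atoms: trimethylsilylacetylene, C#C[Si](C)(C)C
Why: Sonogashira coupling; at room temperature Pd(0) inserts into C–I far faster than into C–Br, so only the iodide is exchanged, and the bulky silyl cap together with the weak amine base keeps the sulfonamide from closing onto the alkyne.

**Step 3**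
Reactants: 5 N-{5-bromo-2-[(trimethylsilyl)ethynyl]phenyl}-4-methylbenzenesulfonamide; 6 N-bromosuccinimide
Product: 7 N-[5-bromo-2-(bromoethynyl)phenyl]-4-methylbenzenesulfonamide
Conditions: NBS (1.1 equiv), AgNO3 (10 mol %), acetone (reagent grade), rt, dark; aqueous work-up
Reagents that add atoms: N-bromosuccinimide, O=C1CCC(=O)N1Br
Why: Silver-catalysed ipso-bromodesilylation of an alkynylsilane with NBS, a known one-step entry to 1-bromoalkynes; the medium is neutral, so the sulfonamide stays protonated and non-nucleophilic, and the bromoalkyne, a poor partner for unactivated NBS, should survive the small excess.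

**Step 4**
Reactants: 7 N-[5-bromo-2-(bromoethynyl)phenyl]-4-methylbenzenesulfonamide; 6 N-bromosuccinimide
Product: 9 2,3,6-tribromo-1-(4-methylbenzenesulfonyl)-1H-indole, via bromirenium zwitterion 8 (not isolated)
Conditions: NBS (1.1 equiv, recrystallised), K2CO3 (0.2 equiv), 4 Å MS, dry MeCN, 0 °C → rt, dark
Reagents that add atoms: N-bromosuccinimide, O=C1CCC(=O)N1Br
Why: Proposed new method: the catalytic carbonate forms the sulfonamide anion, NBS hands Br+ to the C≡C bond to give the short-lived bridged bromirenium zwitterion 8 (in the limit a concerted, nucleophile-assisted anti addition), nitrogen opens it at the bromine-bearing terminus so that N1–C2 and C3–Br arise together, and the succinimide anion released is basic enough to deprotonate the next molecule of 7, which is why the base is needed only in catalytic amount. The closest known reaction type is the 5-endo-dig halocyclisation of N-sulfonyl-2-alkynylanilines bearing carbon-substituted alkynes to 3-haloindoles with iodine/base, N-halosuccinimides or copper(II) halides; a halogen on the alkyne terminus is the untested point, since it lowers the nucleophilicity of the triple bond. The pyrrole ring closes in the 5-endo-dig mode: attack at the aryl-bearing carbon would be a 4-exo closure to a strained four-membered ring and is out of reach, so the tether fixes the regiochemistry even though an open vinyl cation would sit better next to the arene, and the lone pair of the alkynyl bromine helps to carry the charge that builds up at C2. No stereocentre is formed, and aromatisation makes the closure irreversible. The step needs bromination of the alkyne rather than of the anilide ring (position para to nitrogen, the later C5) or of the tolyl methyl group, which is secured by the sulfonyl, ring-bromine and bromoethynyl groups that all deplete the ring, by the acid-free medium and by darkness, while the sieves keep water from intercepting the cationic intermediate. A purely anionic 5-endo closure, known for ortho-(bromoethynyl)sulfonanilides under base, would give a C3-unsubstituted 2-bromoindole that NBS brominates at C3, so this leak ends in 9 as well.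

**Step 5**
Reactants: 9 2,3,6-tribromo-1-(4-methylbenzenesulfonyl)-1H-indole
Product: 10 2,3,6-tribromo-1H-indole
Conditions: LiOH·H2O (3 equiv), THF/H2O (3:1), rt, dark; pH 7 phosphate buffer work-up
Reagents that add atoms: none
Why: Nucleophilic desulfonylation of an N-sulfonylindole by hydroxide attack at sulfur, eased because three bromines make the indole nitrogen a good leaving group; the conditions are non-reducing so all C–Br bonds persist, methanol is left out so that no methyl sulfonate can N-methylate the product, and the buffered work-up avoids the acid that degrades 2-bromoindoles.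

**Compound list**
1 | 5-bromo-2-iodoaniline | Nc1cc(Br)ccc1I | starting material
2 | 4-toluenesulfonyl chloride | Cc1ccc(cc1)S(=O)(=O)Cl | starting material
3 | N-(5-bromo-2-iodophenyl)-4-methylbenzenesulfonamide | Cc1ccc(cc1)S(=O)(=O)Nc1cc(Br)ccc1I | intermediate
4 | trimethylsilylacetylene | C#C[Si](C)(C)C | starting material
5 | N-{5-bromo-2-[(trimethylsilyl)ethynyl]phenyl}-4-methylbenzenesulfonamide | Cc1ccc(cc1)S(=O)(=O)Nc1cc(Br)ccc1C#C[Si](C)(C)C | intermediate
6 | N-bromosuccinimide | O=C1CCC(=O)N1Br | starting material
7 | N-[5-bromo-2-(bromoethynyl)phenyl]-4-methylbenzenesulfonamide | Cc1ccc(cc1)S(=O)(=O)Nc1cc(Br)ccc1C#CBr | intermediate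
8 | bromirenium zwitterion (C≡C of 7 bridged by Br+, sulfonamide nitrogen deprotonated; not isolated) | Cc1ccc(cc1)S(=O)(=O)[N-]c1cc(Br)ccc1C1=C(Br)[Br+]1 | intermediate
9 | 2,3,6-tribromo-1-(4-methylbenzenesulfonyl)-1H-indole | Cc1ccc(cc1)S(=O)(=O)n1c(Br)c(Br)c2ccc(Br)cc21 | intermediate
10 | 2,3,6-tribromo-1H-indole | Brc1ccc2c(Br)c(Br)[nH]c2c1 | target

**Total step count:** 5
**Longest linear sequence:** 5 steps (1 → 3 → 5 → 7 → 9 → 10)

**Steps most likely to fail**

1. Step 4 (Proposed new method).
   - Process at risk: Br+ transfer to the electron-poor bromoalkyne may be slower than bromination of the anilide ring, or slower than interception of the cationic intermediate by outside nucleophiles. Ring closure would then be overtaken.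
   - Fallback (known chemistry; the two bonds are made one after the other instead of together): it sets out from 7. Base-induced anionic 5-endo-dig hydroamination of the bromoalkyne (Cs2CO3, DMF, warm) is a known reaction of ortho-(bromoethynyl)- and ortho-(2,2-dibromovinyl)sulfonanilides, and it should give 2,6-dibromo-1-(4-methylbenzenesulfonyl)-1H-indole F1. Electrophilic aromatic bromination with Br2 in CH2Cl2 at C3, the normal site of attack in N-sulfonylindoles, then leads to 9, where the route is rejoined.

2. Step 5.
   - Process at risk: addition–elimination of hydroxide at C2 of the electron-poor 2-bromo-N-sulfonylindole may compete with attack at sulfur. The liberated 2,3-dibromoindole may also decay slowly on long contact with aqueous base, air and light.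
   - Fallback (change of the N-activating group to one removed by fluoride-triggered fragmentation at a remote silicon atom, so that no nucleophile has to approach the N–S–C2 region): it sets out from 1.
     - Sulfonylation with 2-(trimethylsilyl)ethanesulfonyl chloride in pyridine gives N-(5-bromo-2-iodophenyl)-2-(trimethylsilyl)ethane-1-sulfonamide F2.
     - Sonogashira coupling with 4 gives N-{5-bromo-2-[(trimethylsilyl)ethynyl]phenyl}-2-(trimethylsilyl)ethane-1-sulfonamide F3.
     - NBS with catalytic AgNO3 gives N-[5-bromo-2-(bromoethynyl)phenyl]-2-(trimethylsilyl)ethane-1-sulfonamide F4.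
     - Bromocyclisation under the conditions of step 4 gives 2,3,6-tribromo-1-{[2-(trimethylsilyl)ethyl]sulfonyl}-1H-indole F5.
     - TBAF in THF (0 °C → rt) with a buffered work-up then releases 10, where the route is rejoined.

3. Step 3.
   - Process at risk: the exchange at silicon may be sluggish. That leaves time for N-bromination of the sulfonamide and for silver-promoted ring closure onto the alkyne before the C2 bromine is in place.
   - Fallback (the bromoalkyne is built by elimination instead of electrophilic bromination, with no silver and no NBS): it sets out from 3.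
     - N-deprotonation and iodine/magnesium exchange (i-PrMgCl, then i-PrMgCl·LiCl, THF, −20 °C, a temperature at which C–Br is left alone), followed by a DMF quench, gives N-(5-bromo-2-formylphenyl)-4-methylbenzenesulfonamide F6.
     - Ramirez olefination (CBr4, PPh3, CH2Cl2, 0 °C) gives N-[5-bromo-2-(2,2-dibromoethenyl)phenyl]-4-methylbenzenesulfonamide F7.
     - Dehydrobromination with DBU in MeCN at rt, a known route from 1,1-dibromoalkenes to 1-bromoalkynes, gives 7, where the route is rejoined.

**Further compounds**
F1 | step 4 | 2,6-dibromo-1-(4-methylbenzenesulfonyl)-1H-indole | Cc1ccc(cc1)S(=O)(=O)n1c(Br)cc2ccc(Br)cc21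
F2 | step 5 | N-(5-bromo-2-iodophenyl)-2-(trimethylsilyl)ethane-1-sulfonamide | C[Si](C)(C)CCS(=O)(=O)Nc1cc(Br)ccc1I
F3 | step 5 | N-{5-bromo-2-[(trimethylsilyl)ethynyl]phenyl}-2-(trimethylsilyl)ethane-1-sulfonamide | C[Si](C)(C)CCS(=O)(=O)Nc1cc(Br)ccc1C#C[Si](C)(C)C
F4 | step 5 | N-[5-bromo-2-(bromoethynyl)phenyl]-2-(trimethylsilyl)ethane-1-sulfonamide | C[Si](C)(C)CCS(=O)(=O)Nc1cc(Br)ccc1C#CBr
F5 | step 5 | 2,3,6-tribromo-1-{[2-(trimethylsilyl)ethyl]sulfonyl}-1H-indole | C[Si](C)(C)CCS(=O)(=O)n1c(Br)c(Br)c2ccc(Br)cc21
F6 | step 3 | N-(5-bromo-2-formylphenyl)-4-methylbenzenesulfonamide | Cc1ccc(cc1)S(=O)(=O)Nc1cc(Br)ccc1C=O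
F7 | step 3 | N-[5-bromo-2-(2,2-dibromoethenyl)phenyl]-4-methylbenzenesulfonamide | Cc1ccc(cc1)S(=O)(=O)Nc1cc(Br)ccc1C=C(Br)Br
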